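**Plan**

- Retrosynthesis: the two phenols are masked as methoxymethyl (MOM) ethers. Both bonds at the ester carbonyl carbon are then cut together, C1(ring)–C(=O) and C(=O)–O(chain), leaving a 3-iodocatechol bis-MOM ether, carbon monoxide and (S)-18-methylicosan-1-ol. The alcohol is cut at C16–C17 into a C16 bromo alcohol and a chiral C5 Grignard reagent.
- Enabling feature: the carbonyl carbon is a one-carbon bridge between aromatic C1 of the benzene ring and the primary chain oxygen, so it can be delivered as CO. C1 lies ortho to the C2 oxygen, so the iodide is reachable by directed ortho-lithiation.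
- Forward order: the chain is joined first by copper-catalysed sp3–sp3 coupling; the aryl iodide is made from catechol; iodide, CO and alcohol are united in one palladium-catalysed operation; the MOM groups fall last. No ring is formed, since the benzene ring is bought as catechol.
- Stereochemistry: the only stereocenter, C18 (S), is bought in (S)-1-bromo-2-methylbutane, and no bond to it is made or broken anywhere in the route.

Key step: step 6

Assumption: commercial (S)-1-bromo-2-methylbutane of high enantiomeric purity is used, so the optical purity of the target should equal that of this reagent.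

**Route**

Step 1
Reactants: 1 16-bromohexadecan-1-ol
Product: 2 [(16-bromohexadecyl)oxy](tert-butyl)dimethylsilane
Conditions: TBSCl, imidazole, CH2Cl2, 0 °C to rt
Reagents that add atoms: tert-butyldimethylsilyl chloride (TBSCl), CC(C)(C)[Si](C)(C)Cl
Why: Imidazole-promoted O-silylation of a primary alcohol is routine and removes the acidic proton that would quench the Grignard reagent of step 2, while the primary bromide is untouched.

Step 2
Reactants: 3 (S)-1-bromo-2-methylbutane; 2 [(16-bromohexadecyl)oxy](tert-butyl)dimethylsilane
Product: 5 tert-butyldimethyl{[(18S)-18-methylicosyl]oxy}silane, via (S)-2-methylbutylmagnesium bromide 4 (not isolated)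
Conditions: 3, Mg, THF, 45 °C; then 2, Li2CuCl4 (3 mol %), THF/NMP, −5 °C to rt
Reagents that add atoms: none
Why: Copper-catalysed cross-coupling of a primary alkyl Grignard reagent with a primary alkyl bromide (Kochi coupling) should form the C16–C17 bond; the C18 stereocenter is β to magnesium and takes no part in insertion or coupling, so its (S) configuration is carried over, and the silyl ether is inert.

Step 3
Reactants: 5 tert-butyldimethyl{[(18S)-18-methylicosyl]oxy}silane
Product: 6 (S)-18-methylicosan-1-ol
Conditions: TBAF, THF, rt
Reagents that add atoms: none
Why: Fluoride-induced desilylation, driven by the strong Si–F bond, should free the primary alcohol, and the saturated chain offers nothing else for fluoride to attack.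

Step 4
Reactants: 7 catechol
Product: 8 1,2-bis(methoxymethoxy)benzene
Conditions: MOMCl, i-Pr2NEt, CH2Cl2, 0 °C to rt
Reagents that add atoms: chloromethyl methyl ether (MOMCl), COCCl
Why: Williamson-type O-alkylation of both phenols with the reactive α-chloro ether is standard; the MOM ethers are chosen because they direct the metalation of step 5 and leave under mild acid at the end.

Step 5
Reactants: 8 1,2-bis(methoxymethoxy)benzene
Product: 10 1-iodo-2,3-bis(methoxymethoxy)benzene, via 2,3-bis(methoxymethoxy)phenyllithium 9 (not isolated)
Conditions: n-BuLi (1.1 equiv), THF, 0 °C; then I2, THF, −78 °C to rt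
Reagents that add atoms: iodine, II
Why: Directed ortho-metalation, in which the MOM oxygens coordinate lithium and guide deprotonation to the position next to one OMOM group (the two such positions are equivalent by symmetry), followed by iodinolysis of the aryllithium, should give the 3-iodo compound as a single regioisomer.

Step 6
Reactants: 10 1-iodo-2,3-bis(methoxymethoxy)benzene (1.2 equiv); 11 carbon monoxide; 6 (S)-18-methylicosan-1-ol (1.0 equiv)
Product: 12 (S)-18-methylicosyl 2,3-bis(methoxymethoxy)benzoate
Conditions: CO (1 atm), Pd(OAc)2 (5 mol %), Xantphos (6 mol %), Et3N (3 equiv), toluene, 90 °C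
Reagents that add atoms: carbon monoxide (compound 11), [C-]#[O+]
Why: Pd(OAc)2 is reduced in the flask to zerovalent palladium, which adds oxidatively into the C1–I bond of 10; CO then inserts into the aryl–palladium bond to give an aroyl complex of divalent palladium, and alcohol 6, assisted by Et3N, attacks that acyl group so that the ester is released with triethylammonium iodide and zerovalent palladium re-enters the cycle. The closest known reaction type is the Heck-type palladium-catalysed alkoxycarbonylation of aryl iodides with primary alcohols, for which the wide-bite-angle ligand Xantphos is established at atmospheric CO pressure. No ring is closed and no stereocenter is created; the (S) center at C18 lies seventeen carbons from the reacting hydroxyl and cannot be affected. The step needs chemoselectivity, namely a single CO insertion without α-keto ester formation, no reduction of the C–I bond, and full capture of the more valuable alcohol. This should be secured by the chelating ligand at low CO pressure, by the unhindered primary hydroxyl of 6 as the only nucleophile present, and by the slight excess of 10; the MOM acetals and the saturated chain are inert to the mildly basic medium.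

Step 7
Reactants: 12 (S)-18-methylicosyl 2,3-bis(methoxymethoxy)benzoate
Product: 13 gentiside H, (S)-18-methylicosyl 2,3-dihydroxybenzoate
Conditions: 3 M aq. HCl, THF, 45 °C
Reagents that add atoms: none
Why: Acid-catalysed hydrolysis of the two aryl MOM acetals through oxocarbenium ions should free the catechol, while the benzoate of a primary alcohol is stable to dilute acid at this temperature and the absence of an alcohol co-solvent excludes transesterification.

**Compound list**

1 | 16-bromohexadecan-1-ol | OCCCCCCCCCCCCCCCCBr | starting material
2 | [(16-bromohexadecyl)oxy](tert-butyl)dimethylsilane | CC(C)(C)[Si](C)(C)OCCCCCCCCCCCCCCCCBr | intermediate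
3 | (S)-1-bromo-2-methylbutane | CC[C@H](C)CBr | starting material
4 | (S)-2-methylbutylmagnesium bromide (formed in the flask) | CC[C@H](C)C[Mg]Br | intermediate
5 | tert-butyldimethyl{[(18S)-18-methylicosyl]oxy}silane | CC[C@H](C)CCCCCCCCCCCCCCCCCO[Si](C)(C)C(C)(C)C | intermediate
6 | (S)-18-methylicosan-1-ol | CC[C@H](C)CCCCCCCCCCCCCCCCCO | intermediate
7 | catechol | Oc1ccccc1O | starting material
8 | 1,2-bis(methoxymethoxy)benzene | COCOc1ccccc1OCOC | intermediate
9 | 2,3-bis(methoxymethoxy)phenyllithium (formed in the flask) | [Li]c1cccc(OCOC)c1OCOC | intermediate
10 | 1-iodo-2,3-bis(methoxymethoxy)benzene | COCOc1cccc(I)c1OCOC | intermediate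
11 | carbon monoxide | [C-]#[O+] | starting material
12 | (S)-18-methylicosyl 2,3-bis(methoxymethoxy)benzoate | CC[C@H](C)CCCCCCCCCCCCCCCCCOC(=O)c1cccc(OCOC)c1OCOC | intermediate
13 | gentiside H, (S)-18-methylicosyl 2,3-dihydroxybenzoate | CC[C@H](C)CCCCCCCCCCCCCCCCCOC(=O)c1cccc(O)c1O | target

**Step count**

Total: 7 steps. Longest linear sequence: 5 steps (steps 1, 2, 3, 6, 7); the aryl branch (steps 4, 5) joins at step 6.

**Steps most likely to fail, with fallbacks**

Step 6 (key step). Oxidative addition at the ortho-oxygenated, electron-rich iodide may be slow, hydrodeiodination may compete, and the acylpalladium intermediate may be trapped incompletely by the waxy, near-stoichiometric alcohol. The fallback sets out from 8 and gives up the catalytic carbonylation for a carboxylation–esterification sequence. Compound 8 is lithiated as in step 5 to 9, which is quenched with dry CO2 instead of iodine; careful acidification with cold 1 M HCl to pH 3 should give 2,3-bis(methoxymethoxy)benzoic acid F4. Steglich esterification of this acid with alcohol 6 (DCC, catalytic DMAP, CH2Cl2, rt) returns to the route at 12.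

Step 2. Bromine–magnesium exchange, homocoupling and β-hydride loss may compete with cross-coupling, leaving reduced and eliminated C16 by-products that are hard to separate from the non-polar product. The fallback sets out from 3 and replaces the organometallic coupling by sulfone-anion alkylation.
- Displacement of the bromide of 3 with PhSO2Na (DMF, 80 °C) should give (S)-[(2-methylbutyl)sulfonyl]benzene F1.
- Deprotonation with n-BuLi (THF, −78 °C) gives [(2S)-2-methyl-1-(phenylsulfonyl)butyl]lithium F2.
- This anion is alkylated by the unhindered primary bromide 2 (THF/DMPU, −78 °C to rt) to give tert-butyldimethyl{[(18S)-18-methyl-17-(phenylsulfonyl)icosyl]oxy}silane F3 as a mixture of C17 epimers.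
- Reductive desulfonylation with Mg in MeOH/THF at 50 °C removes the sulfonyl group and the C17 stereocenter with it, returning to the route at 5. C18 carries no acidic hydrogen and should keep its configuration.

Step 7. Before both acetals are cleaved, acid-promoted ester cleavage may set in, and the formaldehyde released may alkylate the electron-rich catechol ring. The fallback sets out from 10 and changes the protecting group so that the last step is neutral.
- Both MOM groups are removed while no ester is present (catalytic HCl, MeOH, rt) to give 3-iodobenzene-1,2-diol F5.
- Benzylation (BnBr, K2CO3, DMF, rt) gives 1,2-bis(benzyloxy)-3-iodobenzene F6.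
- The carbonylation of step 6, run with 11 and 6, gives (S)-18-methylicosyl 2,3-bis(benzyloxy)benzoate F7.
- Hydrogenolysis (H2, 1 atm, 10% Pd/C, EtOAc, rt) arrives at 13.

Further compounds
F1 | step 2 | (S)-[(2-methylbutyl)sulfonyl]benzene | CC[C@H](C)CS(=O)(=O)c1ccccc1
F2 | step 2 | [(2S)-2-methyl-1-(phenylsulfonyl)butyl]lithium | CC[C@H](C)C([Li])S(=O)(=O)c1ccccc1
F3 | step 2 | tert-butyldimethyl{[(18S)-18-methyl-17-(phenylsulfonyl)icosyl]oxy}silane (C17 epimers) | CC[C@H](C)C(CCCCCCCCCCCCCCCCO[Si](C)(C)C(C)(C)C)S(=O)(=O)c1ccccc1
F4 | step 6 | 2,3-bis(methoxymethoxy)benzoic acid | COCOc1cccc(C(=O)O)c1OCOC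
F5 | step 7 | 3-iodobenzene-1,2-diol | Oc1cccc(I)c1O
F6 | step 7 | 1,2-bis(benzyloxy)-3-iodobenzene | Ic1cccc(OCc2ccccc2)c1OCc1ccccc1
F7 | step 7 | (S)-18-methylicosyl 2,3-bis(benzyloxy)benzoate | CC[C@H](C)CCCCCCCCCCCCCCCCCOC(=O)c1cccc(OCc2ccccc2)c1OCc1ccccc1
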